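The ring is numbered C1 (ketone), C2 (ester-bearing alkene carbon), C3, C4 (carbinol), C5 (chain-bearing CH), C6 (CH2). The C1 carbonyl and C4 hydroxyl flank the C2=C3 alkene of the cyclohexenone ring, which is the signature of a ring-opened 1-oxy-7-oxanorbornene. The route rests on a copper-bisoxazoline-catalysed endo [4+2] cycloaddition between a 2-silyloxyfuran (C1–C4 with the acetate arm) and an (E)-enoyl pyrazole carrying the whole geranylgeranyl chain (C5=C6). It forms C4–C5 and C1–C6 and sets both stereocentres. Fluoride then opens the strained silyl ketal bridge to the hydroxy enone, and the acyl activator is lost by decarboxylation.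

Key step: step 8

Remark: commercial monomethyl itaconate is taken as the 4-methyl ester (free acid on the methylidene-bearing carbon), and geranylgeraniol as its all-E isomer.

Step 1
Reactants: 1 monomethyl itaconate; 2 allyl bromide
Product: 3 1-allyl 4-methyl 2-methylidenebutanedioate
Conditions: K2CO3 (1.1 equiv), DMF, 0 °C to rt
Reagents that add atoms: allyl bromide 2, C=CCBr
Why: SN2 O-alkylation of the potassium carboxylate by the allylic bromide should esterify the free acid without touching the methyl ester or the 1,1-disubstituted alkene.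

Step 2
Reactants: 3 1-allyl 4-methyl 2-methylidenebutanedioate
Product: 4 methyl 2-(2-oxo-2,5-dihydrofuran-3-yl)acetate
Conditions: second-generation Grubbs catalyst RuCl2(H2IMes)(PCy3)(=CHPh) (5 mol%), CH2Cl2 (5 mM), reflux
Reagents that add atoms: none
Why: Ring-closing metathesis of an allyl 2-substituted acrylate should close the α-substituted butenolide, driven by loss of ethylene.

Step 3
Reactants: 4 methyl 2-(2-oxo-2,5-dihydrofuran-3-yl)acetate
Product: 5 methyl 2-[2-(triisopropylsilyloxy)furan-3-yl]acetate
Conditions: TIPSOTf (1.05 equiv), Et3N (1.5 equiv), CH2Cl2, 0 °C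
Reagents that add atoms: triisopropylsilyl triflate, CC(C)[Si](OS(=O)(=O)C(F)(F)F)(C(C)C)C(C)C
Why: Soft enolisation of the butenolide (O-silylation, then loss of the ring C5 proton) should give the aromatic 2-silyloxyfuran, aromatisation favouring ring deprotonation over deprotonation of the acetate arm.

Step 4
Reactants: 6 (2E,6E,10E)-geranylgeraniol
Product: 7 (2E,6E,10E)-geranylgeranyl bromide
Conditions: PBr3 (0.4 equiv), Et2O, −10 °C
Reagents that add atoms: phosphorus tribromide, BrP(Br)Br
Why: Conversion of the primary allylic alcohol to the bromide through its phosphite ester (SN2 at low temperature) should retain the E geometry; the bromide is used without chromatography.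

Step 5
Reactants: 7 (2E,6E,10E)-geranylgeranyl bromide; 8 ethyl (E)-3-(pinacolboryl)acrylate
Product: 9 ethyl (2E,5E,9E,13E)-6,10,14,18-tetramethylnonadeca-2,5,9,13,17-pentaenoate
Conditions: Pd(PPh3)4 (5 mol%), CsF (3 equiv), THF, 50 °C
Reagents that add atoms: ethyl (E)-3-(4,4,5,5-tetramethyl-1,3,2-dioxaborolan-2-yl)acrylate 8, CCOC(=O)/C=C/B1OC(C)(C)C(C)(C)O1
Why: In this Suzuki–Miyaura allyl–alkenyl coupling, zerovalent palladium ionises the allylic bromide, and fluoride-promoted transmetalation with reductive elimination at the unsubstituted allyl terminus should give the skipped dienoate with both alkene geometries retained.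

Step 6
Reactants: 9 ethyl (2E,5E,9E,13E)-6,10,14,18-tetramethylnonadeca-2,5,9,13,17-pentaenoate
Product: 10 (2E,5E,9E,13E)-6,10,14,18-tetramethylnonadeca-2,5,9,13,17-pentaenoic acid
Conditions: LiOH·H2O (2 equiv), THF/H2O (3:1), 0 °C to rt; then 1 M HCl to pH 3
Reagents that add atoms: lithium hydroxide, [Li+].[OH-]
Why: Saponification of the unhindered ethyl ester at low temperature should outpace γ-deprotonation, so the skipped 2,5-diene is not drawn into conjugation.

Step 7
Reactants: 10 (2E,5E,9E,13E)-6,10,14,18-tetramethylnonadeca-2,5,9,13,17-pentaenoic acid; 11 3,5-dimethylpyrazole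
Product: 12 (2E,5E,9E,13E)-1-(3,5-dimethylpyrazol-1-yl)-6,10,14,18-tetramethylnonadeca-2,5,9,13,17-pentaen-1-one
Conditions: EDC·HCl (1.3 equiv), DMAP (5 mol%), CH2Cl2, 0 °C
Reagents that add atoms: 3,5-dimethylpyrazole 11, Cc1cc(C)n[nH]1
Why: Carbodiimide-mediated N-acylation of the pyrazole should give the chelating active amide, the short reaction at 0 °C limiting γ-deprotonation of the activated dienoyl unit.

Step 8
Reactants: 5 methyl 2-[2-(triisopropylsilyloxy)furan-3-yl]acetate (1.5 equiv); 12 (2E,5E,9E,13E)-1-(3,5-dimethylpyrazol-1-yl)-6,10,14,18-tetramethylnonadeca-2,5,9,13,17-pentaen-1-one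
Product: 14 C6-(3,5-dimethylpyrazol-1-ylcarbonyl) hydroxy enone (4R 5R), via oxanorbornene silyl ketal 13 (not isolated)
Conditions: Cu(OTf)2 (10 mol%), (R,R)-tBu-box (11 mol%), 4 Å MS, CH2Cl2, −78 to −40 °C; then HF·pyridine, THF/pyridine, −40 to 0 °C
Reagents that add atoms: methyl 2-[2-(triisopropylsilyloxy)furan-3-yl]acetate 5, COC(=O)Cc1ccoc1O[Si](C(C)C)(C(C)C)C(C)C
Why: The enoyl pyrazole chelated to divalent copper is attacked at C5 by the free furan terminus (target C4), and the copper enolate carbon C6 closes onto the silyloxocarbenium carbon C1 in a concerted-asynchronous or stepwise Diels–Alder reaction that forms C4–C5 and C1–C6 in one operation; HF then cleaves the bridgehead silyl ether and the hemiketal collapses, the strain of the 7-oxanorbornene driving C1–O scission to the C1 ketone and the C4 hydroxyl. The closest known reaction types are the copper-bisoxazoline-catalysed Diels–Alder reaction of furan with N-acryloyl imides, the endo-type additions of 2-silyloxyfurans to N-enoyl imides under the same catalysts, and the Diels–Alder/ring-opening of 2-silyloxyfurans to 4-hydroxycyclohexenones. The six-membered carbocycle closes by [4+2] cycloaddition (in the stepwise picture a 6-(enolexo)-exo-trig attack of C6 on C1), transiently building the oxygen-bridged bicycle. C5 is set by the ligand: in the square-planar s-cis chelate a tert-butyl group shields one enoyl face, so the (R,R) complex should deliver the furan to the α-Si/β-Re face (the mirror image of the (S,S) complex, which exposes the α-Re face); C4 is set relative to C5 by the endo transition state, which puts the acyl group endo and therefore the chain exo, syn to the oxygen bridge and so cis to the C4 oxygen after ring opening. The step needs ring closure to outrun silyl transfer to the enolate, which the bulky TIPS group and the absence of a protic additive should secure (this also keeps the chelating β-dicarbonyl masked as the ketal until the quench); regioselectivity follows from the single unsubstituted nucleophilic furan terminus, and the four isolated trisubstituted alkenes are not activated. C6 is formed as an epimerisable β-dicarbonyl centre (drawn trans to the chain) and is removed as a stereocentre in step 9.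

Step 9
Reactants: 14 C6-(3,5-dimethylpyrazol-1-ylcarbonyl) hydroxy enone
Product: 16 CNP0274044.1, via β-keto acid 15 (not isolated)
Conditions: DMAP (20 mol%), THF/H2O (4:1), 45 °C
Reagents that add atoms: none
Why: Nucleophilic catalysis should transfer the active N-acylpyrazole acyl group to water, and the resulting β-keto acid should lose CO2 through the six-membered cyclic transition state at 45 °C (acyl substitution of an active amide, then β-keto acid decarboxylation), leaving C6 as CH2 without touching C4, C5, the methyl ester or the alkenes.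

Compound list

1 | monomethyl itaconate (4-methoxy-2-methylidene-4-oxobutanoic acid) | C=C(CC(=O)OC)C(=O)O | starting material
2 | allyl bromide | C=CCBr | starting material
3 | 1-allyl 4-methyl 2-methylidenebutanedioate | C=CCOC(=O)C(=C)CC(=O)OC | intermediate
4 | methyl 2-(2-oxo-2,5-dihydrofuran-3-yl)acetate | COC(=O)CC1=CCOC1=O | intermediate
5 | methyl 2-[2-(triisopropylsilyloxy)furan-3-yl]acetate | COC(=O)Cc1ccoc1O[Si](C(C)C)(C(C)C)C(C)C | intermediate
6 | (2E,6E,10E)-geranylgeraniol | OC/C=C(\C)CC/C=C(\C)CC/C=C(\C)CCC=C(C)C | starting material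
7 | (2E,6E,10E)-geranylgeranyl bromide | BrC/C=C(\C)CC/C=C(\C)CC/C=C(\C)CCC=C(C)C | intermediate
8 | ethyl (E)-3-(4,4,5,5-tetramethyl-1,3,2-dioxaborolan-2-yl)acrylate | CCOC(=O)/C=C/B1OC(C)(C)C(C)(C)O1 | starting material
9 | ethyl (2E,5E,9E,13E)-6,10,14,18-tetramethylnonadeca-2,5,9,13,17-pentaenoate | CCOC(=O)/C=C/C/C=C(\C)CC/C=C(\C)CC/C=C(\C)CCC=C(C)C | intermediate
10 | (2E,5E,9E,13E)-6,10,14,18-tetramethylnonadeca-2,5,9,13,17-pentaenoic acid | OC(=O)/C=C/C/C=C(\C)CC/C=C(\C)CC/C=C(\C)CCC=C(C)C | intermediate
11 | 3,5-dimethyl-1H-pyrazole | Cc1cc(C)n[nH]1 | starting material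
12 | (2E,5E,9E,13E)-1-(3,5-dimethyl-1H-pyrazol-1-yl)-6,10,14,18-tetramethylnonadeca-2,5,9,13,17-pentaen-1-one | Cc1cc(C)n(n1)C(=O)/C=C/C/C=C(\C)CC/C=C(\C)CC/C=C(\C)CCC=C(C)C | intermediate
13 | methyl 2-[6-endo-(3,5-dimethylpyrazole-1-carbonyl)-5-exo-geranylgeranyl-1-(triisopropylsilyloxy)-7-oxabicyclo[2.2.1]hept-2-en-2-yl]acetate (chain syn to the oxygen bridge, acyl anti) | COC(=O)CC1=C[C@@H]2O[C@@]1(O[Si](C(C)C)(C(C)C)C(C)C)[C@H](C(=O)n3nc(C)cc3C)[C@H]2C/C=C(\C)CC/C=C(\C)CC/C=C(\C)CCC=C(C)C | intermediate
14 | methyl 2-[(3R,4R,5R)-5-(3,5-dimethylpyrazole-1-carbonyl)-3-hydroxy-6-oxo-4-[(2E,6E,10E)-3,7,11,15-tetramethylhexadeca-2,6,10,14-tetraen-1-yl]cyclohex-1-en-1-yl]acetate (hydroxyl and chain cis; acyl trans to chain, labile) | COC(=O)CC1=C[C@H](O)[C@H](C/C=C(\C)CC/C=C(\C)CC/C=C(\C)CCC=C(C)C)[C@@H](C(=O)n2nc(C)cc2C)C1=O | intermediate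
15 | (1R,5R,6R)-5-hydroxy-3-(2-methoxy-2-oxoethyl)-2-oxo-6-[(2E,6E,10E)-3,7,11,15-tetramethylhexadeca-2,6,10,14-tetraen-1-yl]cyclohex-3-ene-1-carboxylic acid | COC(=O)CC1=C[C@H](O)[C@H](C/C=C(\C)CC/C=C(\C)CC/C=C(\C)CCC=C(C)C)[C@@H](C(O)=O)C1=O | intermediate
16 | CNP0274044.1, methyl 2-[(3R,4R)-3-hydroxy-6-oxo-4-[(2E,6E,10E)-3,7,11,15-tetramethylhexadeca-2,6,10,14-tetraen-1-yl]cyclohex-1-en-1-yl]acetate | COC(=O)CC1=C[C@H](O)[C@H](C/C=C(\C)CC/C=C(\C)CC/C=C(\C)CCC=C(C)C)CC1=O | target

Total step count: 9. Longest linear sequence: 6 steps (steps 4, 5, 6, 7, 8, 9).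

Steps most likely to fail

Step 8. Silyl transfer to the copper enolate may intercept the zwitterion before the C1–C6 closure, so that only the open-chain conjugate addition occurs; endo/exo or facial selectivity may also be eroded. The fallback sets out from 5 and 12 and separates the two bond formations. The same copper catalyst is run deliberately in the Mukaiyama–Michael mode with hexafluoroisopropanol as proton source, to give methyl 2-[(5R)-5-[(3R,5E,9E,13E)-1-(3,5-dimethylpyrazol-1-yl)-6,10,14,18-tetramethyl-1-oxononadeca-5,9,13,17-tetraen-3-yl]-2-oxo-2,5-dihydrofuran-3-yl]acetate F1. The N-acylpyrazole of this adduct is then soft-enolised (MgBr2·OEt2, i-Pr2NEt, CH2Cl2, −20 °C), and the magnesium enolate carbon C6 acylates the lactone carbonyl C1 with opening of the lactone (a Dieckmann-type, Hauser–Kraus-like closure). The fallback returns to the route at 14.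

Step 9. The enolised β-dicarbonyl may resist acyl transfer, and competing hydrolysis of the methyl ester or retro-Claisen cleavage at the ring ketone may intervene. The fallback sets out from 14. Transacylation with allyl alcohol (DMAP cat., toluene, 60 °C) gives allyl (1R,5R,6R)-5-hydroxy-3-(2-methoxy-2-oxoethyl)-2-oxo-6-[(2E,6E,10E)-3,7,11,15-tetramethylhexadeca-2,6,10,14-tetraen-1-yl]cyclohex-3-ene-1-carboxylate F2. Neutral Tsuji deallylation–decarboxylation (Pd(PPh3)4 (5 mol%), morpholine, THF, rt) then returns to the route at 16.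

Step 5. The π-allyl palladium intermediate may undergo syn/anti isomerisation with loss of the E geometry at the first chain alkene, couple at the branched terminus, or the base may draw the skipped diene into conjugation. The fallback sets out from 7 and avoids the π-allyl intermediate. Copper-catalysed SN2 vinylation (vinylmagnesium bromide, CuI (10 mol%), THF, −30 °C) gives (4E,8E,12E)-5,9,13,17-tetramethyloctadeca-1,4,8,12,16-pentaene F3. Cross-metathesis of its terminal vinyl group with acrylic acid (second-generation Hoveyda–Grubbs catalyst RuCl2(H2IMes)(=CH-C6H4-2-OiPr) (5 mol%), CH2Cl2, 35 °C) gives the E-enoic acid directly. The fallback returns to the route at 10, bypassing steps 5 and 6.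

Further compounds

F1 | step 8 | methyl 2-[(5R)-5-[(3R,5E,9E,13E)-1-(3,5-dimethylpyrazol-1-yl)-6,10,14,18-tetramethyl-1-oxononadeca-5,9,13,17-tetraen-3-yl]-2-oxo-2,5-dihydrofuran-3-yl]acetate | COC(=O)CC1=C[C@H](OC1=O)[C@H](C/C=C(\C)CC/C=C(\C)CC/C=C(\C)CCC=C(C)C)CC(=O)n2nc(C)cc2C
F2 | step 9 | allyl (1R,5R,6R)-5-hydroxy-3-(2-methoxy-2-oxoethyl)-2-oxo-6-[(2E,6E,10E)-3,7,11,15-tetramethylhexadeca-2,6,10,14-tetraen-1-yl]cyclohex-3-ene-1-carboxylate | COC(=O)CC1=C[C@H](O)[C@H](C/C=C(\C)CC/C=C(\C)CC/C=C(\C)CCC=C(C)C)[C@@H](C(=O)OCC=C)C1=O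
F3 | step 5 | (4E,8E,12E)-5,9,13,17-tetramethyloctadeca-1,4,8,12,16-pentaene | C=CC/C=C(\C)CC/C=C(\C)CC/C=C(\C)CCC=C(C)C
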